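- At 150 min, the last reading, the eta run had made 0.235 M of target and the beta run 0.031 M, so halving the free catalyst cost a factor of 7.58, and I wanted to know what a catalyst could be doing to give so steep a loss.

| flask | starting material | free catalyst | time |
|---|---|---|---|
| eta | 0.500 M | 0.0400 M |  |
| beta | 0.500 M | 0.0200 M |  |
| theta | 0.750 M | 0.0400 M |  |
| alpha | 1.50 M | 0.0200 M | 150 min |

| run | time / min | [target] / M |
|---|---|---|
| eta run | 6.0 | 0.006 |
| eta run | 13 | 0 |
| eta run | 30 | 0.017 |
| eta run | 67 | 0.078 |
| eta run | 150 | 0.235 |
| beta run | 6.0 | 0 |
| beta run | 13 | 0 |
| beta run | 30 | 0.007 |
| beta run | 67 | 0 |
| beta run | 150 | 0.031 |
| theta run | 6.0 | 0 |
| theta run | 13 | 0.006 |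
| theta run | 30 | 0.014 |
| theta run | 67 | 0.112 |
| theta run | 150 | 0.308 |

(standard deviation of a reading: 0.005 M)

- Overall: starting material -> target, with free catalyst as catalyst.
- Constant volume, constant temperature.
- Readings of a species count what is bound in complexes too.
- An order is taken over about fifteen percent of the charge, up and down.

* the power of [starting material] that the first rate follows, about the charge of the eta run; measure it at two percent of starting material made into target (one fixed amount of target, the same in the runs compared)
* the power of [free catalyst] that the first rate follows, about the charge of the eta run; measure it at two percent of starting material made into target
* target in the alpha run at 150 min, as a share of the starting material charged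

- My first estimate was a plain power, which from that factor came to 2.92 at fixed time. I doubted it, since a catalyst that works by turnover should act in proportion to what is working.
- So I supposed that target at fixed time follows the charge minus a fixed amount, the dead charge: 0.0170 M, the free catalyst charge at which the line through the two runs reaches zero target. The working catalyst is then 0.0230 M in the eta run and 0.00304 M in the beta run.
- The objection was that this rests on one small reading. Moving it by its scatter, up and then down, gives a dead charge of 0.0164 M to 0.0175 M, so the estimate held. The two runs cannot separate this line from the power, however, so the choice remained my judgement.
- The eta run has an induction period, with target growing about as the square of time, and on that law the rate at fixed target goes as the square root of the coefficient. About the eta charge, the order in catalyst is then half the charge over the working catalyst, 0.868, which is a rate order at fixed target and so lower than the plain power of 2.92 at fixed time.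
- For starting material, the theta and eta runs at 67 min give a fixed-time order of 0.892, so 0.446 at fixed target.
- The alpha run has the beta run's catalyst charge, so I scaled the beta reading by the charge of starting material, which gave 5.51%. The objection was that the readings at 150 min give a fixed-time order of 0.667, though by then the target read in the eta run stood at 47.0% of its charge, and that order gives 4.30%. I took the middle, 4.90%.
- The forecast gave an order of 0.5 in starting material, an order of 1.8 in free catalyst and 5% for the alpha run, holding that “orders should be compared at fixed target”, and its order in catalyst stood above my 0.868.
- The flask gave an order of 0.53 in starting material, an order of 1.1 in free catalyst and 4.33% for the alpha run.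

    active catalyst + starting material ⇌ catalyst-substrate complex (0.2460 M⁻¹ min⁻¹, 0.007920 min⁻¹)
    catalyst-substrate complex → target + active catalyst (0.6000 min⁻¹)
    free catalyst → active catalyst (0.05178 min⁻¹)
    active catalyst + impurity → spent catalyst

- The order in catalyst came out above my 0.868, and the alpha share below my 4.90%. At the same amount of target, the beta run's rate was 0.24 of the eta run's, which across those two charges is an order of 2.08, steeper than the 1.1 about the eta charge. The alpha run, with 0.00304 M of working catalyst by my dead charge, made 0.0649 M of target in 150 min, which is 21.4 turnovers per working catalyst.

The earlier runs and the new flask are calculated for an exercise; the scatter is artificial.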